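The data stem from a simulated flask from invented constants, and the scatter is random.

**The question.** Which flask ends with more target when the same dose of coupling partner, the limiting reagent at 0.0450 M against 0.050 M of starting material, is either fed over 3.0 min or put in at the start?

all flasks: starting material 0.050 M
- south-west: coupling partner 0.045 M (fed, over 3.0 min); free catalyst 25 µM; run made earlier; the fed solution adds 0.25 times the starting volume
- north: coupling partner 0.045 M (fed, over 3.0 min); free catalyst 38 µM; run made earlier; the fed solution adds 0.25 times the starting volume
- Saturday's: coupling partner 0.0450 M (fed, over 3.0 min); free catalyst 50 µM; the fed solution adds 0.25 times the starting volume; time 3.0 min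
- Sunday's: coupling partner 0.0450 M; free catalyst 50 µM; everything together at the start, the whole solution of coupling partner included, so that from the start the volume is larger by 0.25 times the starting volume; time 3.0 min

- south-west (time / s: target / %, starting material / %): 10.0: 0.4, 100.2; 15.0: 0.7, 100.1; 30.0: 0, 100.0; 60.0: 0.9, 99.0; 120: 2.4, 98.1
- north (time / s: target / %, starting material / %): 10.0: 0, 100.4; 15.0: 0, 100.0; 30.0: 0, 99.7; 60.0: 1.0, 97.5; 120: 4.6, 96.9

(standard deviation of a reading: 0.5 percentage points)

- every charge counts on the volume at the start, and the solution that is fed holds the whole dose
- the analysis behind the earlier runs scatters by 0.5 percentage points, standard deviation

- which one finishes higher in amount of target, in percent of the starting material charged ("neither" within 2 percentage points) (Saturday's / Sunday's / neither)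
- amount of target at the end, in percent of the starting material charged, Saturday's
- amount of target at the end, in percent of the starting material charged, Sunday's

**First instants.** Saturday's opens with no coupling partner, and the earlier fed runs show what that means: up to 30.0 s their target readings stay within about 2 standard deviations of zero. Sunday's holds its whole dose, diluted by the larger volume, from the start.

**The middle.** From 60.0 s to 120 s, target grows by a factor of 2.67 in the south-west run and 4.60 in the north run. These scattered readings lie on either side of the 4 expected for growth with time squared, so I take the rate as first order in coupling partner. At 1.50 min, Saturday's has half of the dose in but a smaller volume, so I reckon its rate at 0.617 of Sunday's.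

**The end.** When the feed closes, both flasks hold the same charge in the same volume, so I reckon their rates meet, apart from what has reacted. I divide the rate integrated over the feed in the fed flask by the same integral in the all-in flask. Rate constant, catalyst charge and time cancel, and with the feed volume of 0.25 this leaves 0.579, the exposure ratio: fed target over all-in target at the close of the feed, at low conversion, for a rate first order in catalyst, starting material and coupling partner. Sunday's lead is then 0.728 of Saturday's figure. I take the north reading at 120 s, from a run with less catalyst and less time than Saturday's, as a rough low estimate of Saturday's figure; it gives a lead of 3.4 percentage points, against a margin of 2 points.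

**The forecast.** It gives 11% (8.5% to 15%) for Saturday's and 17.5% (13.5% to 24%) for Sunday's, and picks Sunday's, noting that in Sunday's “the partner is present at full dose throughout”. Its ratio of 0.629 differs from my 0.579, though the direction is the same.

**The result.** Sunday's finishes higher, at 14.1% against 9.83%, a ratio of 0.699, above the exposure ratio.

    starting material + free catalyst → catalyst intermediate A (k = 130 /M/s)
    coupling partner + catalyst intermediate A ⇌ catalyst intermediate B (K = 51.0 /M, k = 150 /M/s)
    catalyst intermediate B → by-product + catalyst intermediate C (k = 2.10 /s)
    catalyst intermediate C → free catalyst + target (k = 9.10 /s)

**Exposure again.** At 1.50 min, Saturday's holds coupling partner at 46.1% of its charge, half of Sunday's 92.0%, but catalyst intermediate B at 29.1% of the catalyst against Sunday's 37.3%. Read as a power of the exposure ratio, the result gives an exponent of 0.655. A further flask, like Saturday's but with 0.018 M of coupling partner, has 0.400 of Saturday's exposure, so that exponent gives it 5.39% target. That flask holds 5.48%.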